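| flask | solid substrate | coupling partner | remark | time |
|---|---|---|---|---|
| maple | 0.13 M | 3 equiv | run made earlier |  |
| elm | 0.30 M | 3 equiv | run made earlier |  |
| flask | 0.20 M | 3.00 equiv |  | 6.0 h |

| run | time / h | target / % | solid product / % |
|---|---|---|---|
| maple | 0.833 | 1.8 | 0.3 |
| maple | 2.00 | 5.3 | 0.1 |
| maple | 4.00 | 6.8 | 0 |
| maple | 6.00 | 6.6 | 0 |
| elm | 0.833 | 0.9 | 0.4 |
| elm | 2.00 | 2.1 | 0 |
| elm | 4.00 | 3.8 | 0 |
| elm | 6.00 | 3.1 | 0.6 |

(standard deviation of a reading: 0.5 percentage points)

- for target the solid product is counted in
- as a solid, counted per litre of solution: solid substrate, solid product
- at the start none of the solid substrate is in solution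
- dissolved substrate means what is dissolved; the solid is not counted in it

* target and solid product together at 6.0 h, in percent of the solid substrate charged
* concentration of dissolved substrate in solution at 6.0 h, in percent of saturation

1. The maple run, charged with less solid substrate than the elm run, gains target faster as a fraction of its charge. I read the target column by itself, since it already counts the solid product. Over the first 2.00 h, maple gains 0.0265 /h and elm 0.0105 /h.

2. Then both slopes read smaller. Up to 4.00 h, the maple rate is 0.00750 /h, down by a factor of 3.53, and the elm rate is 0.00850 /h, down by a factor of 1.24. Both factors are readings, and the elm factor is too small to stand clear of the scatter.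

3. By 6.00 h, maple has moved 0.2 percentage points and elm 0.7 points, both downward, against a scatter of 0.5 points per reading. So I call both runs flat and average their last two readings: 6.70% for maple and 3.45% for elm.

4. I join these two ends with the loading exponent, the slope of ln(plateau fraction) against ln(loading), taken as a positive number: 0.794. It is a reading and carries the scatter of its two ends.

5. Carried from maple to 0.20 M, my own estimate for target and solid product together is 4.76%, a little lower than the forecast's 5%.

6. The forecast gives 5% (3.9% to 6.2%) for target and solid product together and, for dissolved substrate, 100% of saturation (88% to 100%), reasoning “Loading-independent rates imply solution held at saturation by excess solid”.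

7. At 6.0 h the flask gives 4.87% of target and solid product together, against my 4.76%, and dissolved substrate at 15.2% of saturation, lower than the forecast's 100%.

    dissolved substrate + target → side product (k = 30.0 /M/h)
    dissolved substrate + coupling partner → target (k = 2.80 /M/h)
    solid product ⇌ target, rate k3*(cs3 - [target]) while solid is left; crystals form when [target] > cs3 (solubility = 0.0830 M, k = 17.0 /h)
    solid substrate ⇌ dissolved substrate, rate k4*(cs4 - [dissolved substrate]) while solid is left; crystals form when [dissolved substrate] > cs4 (solubility = 0.100 M, k = 0.110 /h)
    2 coupling partner → homo dimer (k = 0.770 /M/h)

8. Take a neighbouring flask, the same recipe with 0.050 M of solid substrate, which lies below both earlier runs. For target and solid product together, the exponent 0.794 carried from maple gives 14.3%, and that neighbour gives 11.4%, less than the reckoning. At 6.00 h, the neighbour holds 0% solid substrate, where the flask holds 70.4%. Its side product, each counted twice, stands at 55.1%, where the flask has 17.1%.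

(The earlier runs and the new flask stem from a simulated flask for an exercise, and the scatter is random.)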